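The numbering is cembrane-type: C1 is the ring-fusion CH, C2–C13 run round the carbocycle, C14 is the O–CH, C15 is the lactone carbon bearing exocyclic C17, C16 is the carbonyl, Cl sits on C11 and the carbinol is C12. The target is (1R,3E,7E,11S,12R,14S).
The enabling feature is that the trans-fused α-methylene-γ-butyrolactone ring (O, C14, C1, C15, C16) shares its C1–C14 bond with the 14-membered ring C1–C14. It is therefore the retron of a 2-(methoxycarbonyl)allyl boronate adding through C1 to a C14 aldehyde, one event that closes both rings.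
The retrosynthetic cuts, in order, are O12–Si, then O14–C16 and C1–C14, then C15–C17, C1–C2, C13–C14, C11–Cl and the C11/C12/C13 oxygenation. This leads back to (2E,6E)-farnesol, which supplies C2–C13 and all three methyl groups.
In the forward direction the farnesyl chain is first functionalised at its west end (C13 hydroxylation, epoxidation, chloride opening, C14 by methylenation and hydroboration). It is then extended at its east end (propiolate for C1/C15/C16, borylmethyl for C17), and the carbocycle closes first and the lactone second, in one flask.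
C12 (R) and C11 (S) come from a Sharpless epoxidation with D-(−)-diethyl tartrate and invertive chloride opening at C11, and both ring E-alkenes come from farnesol. The anti C1/C14 relation comes from the boronate alkene geometry in a chair transition state, and its sense (1R,14S) comes from the C12 centre.
Key step: step 15

Remark on the chemistry: in the alkenylalane and the allylboronates C2 lies trans to the C17 position. This is the arrangement of an E-crotyl reagent and is needed for an anti adduct. Because CO2Me outranks CH2B, the CIP descriptor of this alkene in the boronates is Z.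
Assumption: commercial (2E,6E)-farnesol is taken as a single geometric isomer.

Step 1
Reactants: 1 (2E,6E)-farnesol
Product: 2 (2E,6E)-farnesyl acetate
Conditions: Ac2O, pyridine, DMAP (cat.), CH2Cl2, 0 °C to rt
Reagents that add atoms: acetic anhydride CC(=O)OC(C)=O
Why: DMAP-catalysed O-acetylation masks the C2 hydroxyl as an ester that survives the oxidative and Lewis-acidic steps ahead and lowers the electron density of the C3=C4 alkene, which steers the next oxidation to the far end of the chain.

Step 2
Reactants: 2 (2E,6E)-farnesyl acetate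
Product: 3 (2E,6E,10E)-12-hydroxyfarnesyl acetate (C13 carbinol, C11=C12 still E)
Conditions: SeO2 (20 mol %), t-BuOOH, salicylic acid (10 mol %), CH2Cl2, 0 °C to rt, stopped before full conversion
Reagents that add atoms: tert-butyl hydroperoxide CC(C)(C)OO (terminal oxygen source); selenium dioxide O=[Se]=O (oxygen carrier)
Why: Riley allylic oxidation (ene reaction followed by a 2,3-sigmatropic shift) prefers the most electron-rich terminal trisubstituted alkene and hydroxylates its E-methyl group, a selectivity that is well established for farnesyl esters, so C13 becomes a carbinol and C11=C12 stays E.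

Step 3
Reactants: 3 (2E,6E,10E)-12-hydroxyfarnesyl acetate
Product: 4 (11R,12R)-11,12-epoxy C13 alcohol, that is (2E,6E,10R,11R)-10,11-epoxy-12-hydroxy-3,7,11-trimethyldodeca-2,6-dien-1-yl acetate
Conditions: Ti(OiPr)4 (10 mol %), D-(−)-diethyl tartrate (12 mol %), anhydrous t-BuOOH, 4 Å MS, CH2Cl2, −20 °C
Reagents that add atoms: tert-butyl hydroperoxide CC(C)(C)OO
Why: Sharpless asymmetric epoxidation touches only the alkene whose allylic hydroxyl binds to titanium, and for an E-2-methylalk-2-en-1-ol the D-(−)-tartrate catalyst gives the (2R,3R)-epoxy alcohol, which fixes C12 as R for good and C11 as R for the time being.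

Step 4
Reactants: 4 (11R,12R)-epoxy alcohol
Product: 5 (11S,12R)-11-chloro-12,13-diol, that is (2E,6E,10S,11R)-10-chloro-11,12-dihydroxy-3,7,11-trimethyldodeca-2,6-dien-1-yl acetate
Conditions: ClTi(OiPr)3 (1.5 equiv), CH2Cl2, 0 °C to rt; aq. tartaric acid work-up
Reagents that add atoms: chlorotitanium triisopropoxide CC(C)O[Ti](Cl)(OC(C)C)OC(C)C
Why: In this titanium-assisted nucleophilic opening of a 2,3-epoxy alcohol, alkoxide exchange ties the C13 oxygen and the epoxide oxygen to one titanium centre, and chloride then attacks the distal secondary C11 from the rear (SN2, R to S) rather than the quaternary C12, whose cationic character is damped by the adjacent C13–O bond, so that C12–O keeps its configuration.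

Step 5
Reactants: 5 (11S,12R)-chlorodiol
Product: 6 O12,O13-bis(triethylsilyl) ether of 5
Conditions: TESOTf (2.5 equiv), 2,6-lutidine, CH2Cl2, −78 to 0 °C
Reagents that add atoms: triethylsilyl triflate CC[Si](CC)(CC)OS(=O)(=O)C(F)(F)F
Why: Silyl triflate silylation covers the primary and the hindered tertiary hydroxyl in one operation with a non-nucleophilic base, so that no alkoxide able to displace the neighbouring chloride is ever formed.

Step 6
Reactants: 6 bis(triethylsilyl) ether
Product: 7 C13 aldehyde, that is (2E,6E,10S,11R)-10-chloro-3,7,11-trimethyl-12-oxo-11-(triethylsilyloxy)dodeca-2,6-dien-1-yl acetate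
Conditions: (COCl)2 (4 equiv), DMSO (8 equiv), CH2Cl2, −78 to −40 °C; then Et3N, −78 to 0 °C
Reagents that add atoms: none
Why: This is a Swern oxidation applied directly to a silyl ether, a known primary-selective reaction in which the chlorosulfonium reagent cleaves and oxidises the primary TES ether while the tertiary one stays, and the aldehyde cannot epimerise because C12 carries no hydrogen.

Step 7
Reactants: 7 C13 aldehyde; 8 methyltriphenylphosphonium bromide
Product: 10 C13=C14 vinyl compound (2E,6E,10S,11R)-10-chloro-3,7,11-trimethyl-11-(triethylsilyloxy)trideca-2,6,12-trien-1-yl acetate, via methylenetriphenylphosphorane 9 (not isolated)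
Conditions: 8 (1.6 equiv), KN(SiMe3)2 (1.5 equiv), THF, 0 °C; then 7, −78 to 0 °C
Reagents that add atoms: methyltriphenylphosphonium bromide (8) C[P+](c1ccccc1)(c1ccccc1)c1ccccc1.[Br-]
Why: Wittig methylenation brings in C14, and the non-enolisable aldehyde reacts with the ylide far faster than the acetate does at low temperature.

Step 8
Reactants: 10 C13=C14 vinyl compound
Product: 12 C14 primary alcohol (2E,6E,10S,11R)-10-chloro-13-hydroxy-3,7,11-trimethyl-11-(triethylsilyloxy)trideca-2,6-dien-1-yl acetate, via B-alkyl-9-BBN adduct 11 (not isolated)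
Conditions: 9-BBN (1.3 equiv), THF, 0 °C to rt; then 30% H2O2, 3 M aq. NaOAc, 0 °C to rt
Reagents that add atoms: hydrogen peroxide OO; 9-borabicyclo[3.3.1]nonane B1C2CCCC1CCC2 (boron and its ring only in 11)
Why: In this hydroboration–oxidation 9-BBN adds to the monosubstituted C13=C14 alkene orders of magnitude faster than to trisubstituted alkenes and places boron on terminal C14, and the buffered peroxide work-up spares the acetate and the silyl ether.

Step 9
Reactants: 12 C14 primary alcohol
Product: 13 O12,O14-bis(triethylsilyl) ether acetate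
Conditions: TESCl, imidazole, CH2Cl2, 0 °C
Reagents that add atoms: chlorotriethylsilane CC[Si](Cl)(CC)CC
Why: Standard silylation of the primary alcohol gives a C14 mask that withstands hydride, carbonate base and the alane and that can later be oxidised directly to the aldehyde.

Step 10
Reactants: 13 bis(triethylsilyl) ether acetate
Product: 14 allylic alcohol (2E,6E,10S,11R)-10-chloro-3,7,11-trimethyl-11,13-bis(triethylsilyloxy)trideca-2,6-dien-1-ol
Conditions: i-Bu2AlH (2.3 equiv), CH2Cl2, −78 °C; aq. potassium sodium tartrate
Reagents that add atoms: none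
Why: Reductive ester cleavage at low temperature frees the C2 alcohol without the basic methanol that could loosen the primary silyl ether, and neither the alkyl chloride nor the silyl ethers react with the hydride at −78 °C.

Step 11
Reactants: 14 allylic alcohol
Product: 16 allylic bromide (2E,6E,10S,11R)-1-bromo-10-chloro-3,7,11-trimethyl-11,13-bis(triethylsilyloxy)trideca-2,6-diene, via allylic mesylate 15 (not isolated)
Conditions: MsCl, Et3N, THF, −40 °C; then LiBr (4 equiv), THF, 0 °C
Reagents that add atoms: lithium bromide [Li+].[Br-]; methanesulfonyl chloride CS(=O)(=O)Cl (mesyl group only in 15)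
Why: Mesylation followed by in situ SN2 displacement with bromide is the standard mild way from farnesol-type alcohols to primary allylic bromides without allylic transposition or loss of the E geometry.

Step 12
Reactants: 16 allylic bromide; 17 methyl propiolate
Product: 18 skipped enynoate methyl (5E,9E,13S,14R)-13-chloro-6,10,14-trimethyl-14,16-bis(triethylsilyloxy)hexadeca-5,9-dien-2-ynoate
Conditions: 17 (1.5 equiv), CuI (20 mol %), K2CO3 (1.5 equiv), n-Bu4NI (10 mol %), DMF, 0 °C to rt
Reagents that add atoms: methyl propiolate (17) C#CC(=O)OC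
Why: In this copper-catalysed allylation of a terminal alkyne the copper acetylide of the propiolate displaces the primary bromide at the unhindered C2 to form C1–C2 with retention of the C3=C4 geometry, and the weak carbonate base is chosen to limit isomerisation of the doubly activated C2 methylene.

Step 13
Reactants: 18 skipped enynoate; 19 2-(iodomethyl)-4,4,5,5-tetramethyl-1,3,2-dioxaborolane
Product: 21 allylboronate methyl (2Z,5E,9E,13S,14R)-13-chloro-6,10,14-trimethyl-2-[(4,4,5,5-tetramethyl-1,3,2-dioxaborolan-2-yl)methyl]-14,16-bis(triethylsilyloxy)hexadeca-2,5,9-trienoate, via alkenylalane 20 (not isolated)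
Conditions: i-Bu2AlH (1.3 equiv), HMPA (2.5 equiv), THF, 0 °C; 18, 0 °C; then 19 (1.6 equiv), 0 °C to rt
Reagents that add atoms: 2-(iodomethyl)-4,4,5,5-tetramethyl-1,3,2-dioxaborolane (19) ICB1OC(C)(C)C(C)(C)O1; diisobutylaluminium hydride CC(C)C[AlH]CC(C)C (aluminium only in 20)
Why: In this conjugate hydroalumination of an ynoate followed by alkylation of the α-aluminated enoate, a known route to 3-substituted 2-(alkoxycarbonyl)allylboronates, H and Al add syn across C1≡C15 and the alkenylalane displaces iodide from 19 with retention, so that C17 ends up trans to C2.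

Step 14
Reactants: 21 allylboronate bis(triethylsilyl) ether
Product: 22 seco aldehyde methyl (2Z,5E,9E,13S,14R)-13-chloro-6,10,14-trimethyl-16-oxo-2-[(4,4,5,5-tetramethyl-1,3,2-dioxaborolan-2-yl)methyl]-14-(triethylsilyloxy)hexadeca-2,5,9-trienoate
Conditions: (COCl)2 (4 equiv), DMSO (8 equiv), CH2Cl2, −78 to −40 °C; then Et3N, −78 to 0 °C; used at once
Reagents that add atoms: none
Why: Swern oxidation applied directly to the primary TES ether, as in step 6, unmasks the C14 aldehyde under cold non-aqueous conditions that leave the tertiary TES ether, the enoate and the ester-deactivated allylboronate alone, and the uncatalysed allylboration is too slow to interfere during isolation.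

Step 15
Reactants: 22 seco aldehyde
Product: 24 O12-triethylsilyl ether of the target (1R,3E,7E,11S,12R,14S), via macrocyclic pinacol borate 23 (not isolated)
Conditions: 22 in CH2Cl2 added by syringe pump over 20 h to Sc(OTf)3 (1.0 equiv), 4 Å MS, CH2Cl2, rt (final 1 mM); then p-TsOH·H2O (10 mol %), rt
Reagents that add atoms: none
Why: Proposed new method: Sc(OTf)3 binds a pinacol oxygen and so raises the Lewis acidity of boron, the C14 aldehyde coordinates to boron, and C1 adds to C14 through a closed six-membered chair (B, O, C14, C1, C15, C17) while the π-bond shifts to C15=C17, after which the borate oxygen of 23 attacks the C16 ester under acid catalysis and MeOBpin leaves. The closest known reactions are the Lewis-acid-catalysed intermolecular allylboration–lactonisation of aldehydes with 2-(alkoxycarbonyl)allylboronates, intramolecular allylborations that form five- to seven-membered rings, and macrocyclising Nozaki–Hiyama–Kishi allylations with 2-(alkoxycarbonyl)allyl bromides, so that only the closure of a 14-membered ring inside the allylboration transition state is new. The carbocycle closes 14-exo-trig (C14=O and C1=C15 both lie outside the ring that forms) and the lactone closes 5-exo-trig by addition–elimination of O14 at C16. The anti C1/C14 relation, which becomes the trans ring fusion, is controlled by the alkene geometry, because C2 (trans to C17) and C13 both take equatorial places on the chair. The absolute sense (attack on the Re face of the aldehyde, 1R,14S, C14–O syn to C12–O) is controlled by the C12 centre, since in the extended C11–C14 backbone favoured by the forming ring the bulky boron-bound O14 must lie 1,3-parallel either to the C12 methyl group or to the slimmer C12–O bond and should choose the latter. The step also needs cyclisation to outrun oligomerisation and the aldehyde to stay untouched until activation, which is secured by slow addition to a full equivalent of promoter, by the two rigid E-trisubstituted alkenes that cut down the chain rotors, and by the ester group that makes the boronate inert without Lewis acid.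

Step 16
Reactants: 24 O12-triethylsilyl ether of the target
Product: 25 target, (1R,3E,7E,11S,12R,14S)-11-chloro-12-hydroxycembra-3,7,15(17)-trien-16,14-olide
Conditions: HF·pyridine, THF, 0 °C to rt
Reagents that add atoms: none
Why: Fluoride-assisted acidic desilylation removes the tertiary TES ether without generating an alkoxide, so the chlorohydrin cannot close to an epoxide and the α-methylene lactone meets no basic nucleophile.

Compound list
1 | (2E,6E)-farnesol | CC(C)=CCC/C(C)=C/CC/C(C)=C/CO | starting material
2 | (2E,6E)-farnesyl acetate | CC(C)=CCC/C(C)=C/CC/C(C)=C/COC(C)=O | intermediate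
3 | (2E,6E,10E)-12-hydroxy-3,7,11-trimethyldodeca-2,6,10-trien-1-yl acetate | OC/C(C)=C/CC/C(C)=C/CC/C(C)=C/COC(C)=O | intermediate
4 | (2E,6E,10R,11R)-10,11-epoxy-12-hydroxy-3,7,11-trimethyldodeca-2,6-dien-1-yl acetate (C11 R, C12 R) | OC[C@@]1(C)O[C@@H]1CC/C(C)=C/CC/C(C)=C/COC(C)=O | intermediate
5 | (2E,6E,10S,11R)-10-chloro-11,12-dihydroxy-3,7,11-trimethyldodeca-2,6-dien-1-yl acetate (C11 S, C12 R) | OC[C@@](C)(O)[C@@H](Cl)CC/C(C)=C/CC/C(C)=C/COC(C)=O | intermediate
6 | (2E,6E,10S,11R)-10-chloro-3,7,11-trimethyl-11,12-bis(triethylsilyloxy)dodeca-2,6-dien-1-yl acetate | CC[Si](CC)(CC)OC[C@@](C)(O[Si](CC)(CC)CC)[C@@H](Cl)CC/C(C)=C/CC/C(C)=C/COC(C)=O | intermediate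
7 | (2E,6E,10S,11R)-10-chloro-3,7,11-trimethyl-12-oxo-11-(triethylsilyloxy)dodeca-2,6-dien-1-yl acetate | O=C[C@@](C)(O[Si](CC)(CC)CC)[C@@H](Cl)CC/C(C)=C/CC/C(C)=C/COC(C)=O | intermediate
8 | methyltriphenylphosphonium bromide | C[P+](c1ccccc1)(c1ccccc1)c1ccccc1.[Br-] | starting material
9 | methylenetriphenylphosphorane | C=P(c1ccccc1)(c1ccccc1)c1ccccc1 | intermediate
10 | (2E,6E,10S,11R)-10-chloro-3,7,11-trimethyl-11-(triethylsilyloxy)trideca-2,6,12-trien-1-yl acetate | C=C[C@@](C)(O[Si](CC)(CC)CC)[C@@H](Cl)CC/C(C)=C/CC/C(C)=C/COC(C)=O | intermediate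
11 | B-alkyl-9-BBN adduct of 10 (boron on C14) | C1CCC2CCCC1B2CC[C@@](C)(O[Si](CC)(CC)CC)[C@@H](Cl)CC/C(C)=C/CC/C(C)=C/COC(C)=O | intermediate
12 | (2E,6E,10S,11R)-10-chloro-13-hydroxy-3,7,11-trimethyl-11-(triethylsilyloxy)trideca-2,6-dien-1-yl acetate | OCC[C@@](C)(O[Si](CC)(CC)CC)[C@@H](Cl)CC/C(C)=C/CC/C(C)=C/COC(C)=O | intermediate
13 | (2E,6E,10S,11R)-10-chloro-3,7,11-trimethyl-11,13-bis(triethylsilyloxy)trideca-2,6-dien-1-yl acetate | CC[Si](CC)(CC)OCC[C@@](C)(O[Si](CC)(CC)CC)[C@@H](Cl)CC/C(C)=C/CC/C(C)=C/COC(C)=O | intermediate
14 | (2E,6E,10S,11R)-10-chloro-3,7,11-trimethyl-11,13-bis(triethylsilyloxy)trideca-2,6-dien-1-ol | CC[Si](CC)(CC)OCC[C@@](C)(O[Si](CC)(CC)CC)[C@@H](Cl)CC/C(C)=C/CC/C(C)=C/CO | intermediate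
15 | methanesulfonate of 14 | CC[Si](CC)(CC)OCC[C@@](C)(O[Si](CC)(CC)CC)[C@@H](Cl)CC/C(C)=C/CC/C(C)=C/COS(C)(=O)=O | intermediate
16 | (2E,6E,10S,11R)-1-bromo-10-chloro-3,7,11-trimethyl-11,13-bis(triethylsilyloxy)trideca-2,6-diene | CC[Si](CC)(CC)OCC[C@@](C)(O[Si](CC)(CC)CC)[C@@H](Cl)CC/C(C)=C/CC/C(C)=C/CBr | intermediate
17 | methyl propiolate | C#CC(=O)OC | starting material
18 | methyl (5E,9E,13S,14R)-13-chloro-6,10,14-trimethyl-14,16-bis(triethylsilyloxy)hexadeca-5,9-dien-2-ynoate | CC[Si](CC)(CC)OCC[C@@](C)(O[Si](CC)(CC)CC)[C@@H](Cl)CC/C(C)=C/CC/C(C)=C/CC#CC(=O)OC | intermediate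
19 | 2-(iodomethyl)-4,4,5,5-tetramethyl-1,3,2-dioxaborolane | ICB1OC(C)(C)C(C)(C)O1 | starting material
20 | α-(diisobutylalumino)enoate from 18 (Al on C15, trans to C2) | CC[Si](CC)(CC)OCC[C@@](C)(O[Si](CC)(CC)CC)[C@@H](Cl)CC/C(C)=C/CC/C(C)=C/C/C=C(/[Al](CC(C)C)CC(C)C)C(=O)OC | intermediate
21 | methyl (2Z,5E,9E,13S,14R)-13-chloro-6,10,14-trimethyl-2-[(4,4,5,5-tetramethyl-1,3,2-dioxaborolan-2-yl)methyl]-14,16-bis(triethylsilyloxy)hexadeca-2,5,9-trienoate | CC[Si](CC)(CC)OCC[C@@](C)(O[Si](CC)(CC)CC)[C@@H](Cl)CC/C(C)=C/CC/C(C)=C/C/C=C(/CB1OC(C)(C)C(C)(C)O1)C(=O)OC | intermediate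
22 | methyl (2Z,5E,9E,13S,14R)-13-chloro-6,10,14-trimethyl-16-oxo-2-[(4,4,5,5-tetramethyl-1,3,2-dioxaborolan-2-yl)methyl]-14-(triethylsilyloxy)hexadeca-2,5,9-trienoate (seco aldehyde) | O=CC[C@@](C)(O[Si](CC)(CC)CC)[C@@H](Cl)CC/C(C)=C/CC/C(C)=C/C/C=C(/CB1OC(C)(C)C(C)(C)O1)C(=O)OC | intermediate
23 | macrocyclic pinacol borate (1R,11S,12R,14S): C14–O–Bpin, C1 bearing C15(=C17H2)CO2Me, O12-TES | CC1(C)OB(O[C@H]2C[C@@](C)(O[Si](CC)(CC)CC)[C@@H](Cl)CC/C(C)=C/CC/C(C)=C/C[C@@H]2C(=C)C(=O)OC)OC1(C)C | intermediate
24 | (1R,3E,7E,11S,12R,14S)-11-chloro-12-(triethylsilyloxy)cembra-3,7,15(17)-trien-16,14-olide | C=C1C(=O)O[C@H]2C[C@@](C)(O[Si](CC)(CC)CC)[C@@H](Cl)CC/C(C)=C/CC/C(C)=C/C[C@H]12 | intermediate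
25 | (1R,3E,7E,11S,12R,14S)-11-chloro-12-hydroxycembra-3,7,15(17)-trien-16,14-olide (CNP0247658.1) | C=C1C(=O)O[C@H]2C[C@@](C)(O)[C@@H](Cl)CC/C(C)=C/CC/C(C)=C/C[C@H]12 | target

Total step count: 16. Longest linear sequence: 16 steps, from 1 to 25. Compounds 8, 17 and 19 are bought and enter directly.

Steps most likely to fail

1) Step 15.
- **What may go wrong:** Ring closure may be too slow at high dilution. Oligomerisation, Lewis-acid-induced loss of the silyl ether or β-elimination at the aldehyde could then take over. The aldehyde face may also be chosen with poor selectivity relative to C12.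

2) Step 13.
- **What may go wrong:** The α-aluminated enoate may isomerise through its allenolate form before it is alkylated, which erodes the alkene geometry on which the trans fusion depends. The alkylation with 19 may also stall.
- **Fallback:** It sets out from 18 and comes back at 21. The nucleophilic alane is replaced by a stereoretentive cross-coupling.
  - Syn hydrostannation of 18 with Bu3SnH and Pd(PPh3)4 should give the α-stannyl enoate F1.
  - Iododestannylation with I2 at low temperature should give the α-iodo enoate F2 with retention.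
  - A Negishi coupling of F2, catalysed by Pd(PPh3)4, with (pinacolboryl)methylzinc iodide F3, made from 19 and zinc dust, should deliver 21 with C17 trans to C2.

3) Step 4.
- **What may go wrong:** Chloride may attack the tertiary C12 instead of C11. Ionisation of the activated epoxide may also trigger cation–olefin cyclisation onto the C7=C8 alkene.
- **Fallback:** It sets out from 4 and comes back at 7. The regiochemistry is governed by an electronic bias instead of chelation.
  - Parikh–Doering oxidation of 4 (SO3·pyridine, DMSO, Et3N) should give the epoxy aldehyde F4.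
  - The formyl group of F4 shuts off both cation formation and SN2 attack at C12. LiCl and AcOH in THF should therefore open it at C11 with inversion, the way metal halides open glycidic esters and α,β-epoxy ketones at the β-carbon, to give the β-chloro-α-hydroxy aldehyde F5.
  - Silylation with TESOTf and 2,6-lutidine then gives 7.

Further compounds
F1 | step 13 | methyl (2E,5E,9E,13S,14R)-13-chloro-6,10,14-trimethyl-2-(tributylstannyl)-14,16-bis(triethylsilyloxy)hexadeca-2,5,9-trienoate | CC[Si](CC)(CC)OCC[C@@](C)(O[Si](CC)(CC)CC)[C@@H](Cl)CC/C(C)=C/CC/C(C)=C/C/C=C(/[Sn](CCCC)(CCCC)CCCC)C(=O)OC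
F2 | step 13 | methyl (2E,5E,9E,13S,14R)-13-chloro-2-iodo-6,10,14-trimethyl-14,16-bis(triethylsilyloxy)hexadeca-2,5,9-trienoate | CC[Si](CC)(CC)OCC[C@@](C)(O[Si](CC)(CC)CC)[C@@H](Cl)CC/C(C)=C/CC/C(C)=C/C/C=C(/I)C(=O)OC
F3 | step 13 | [(4,4,5,5-tetramethyl-1,3,2-dioxaborolan-2-yl)methyl]zinc iodide | I[Zn]CB1OC(C)(C)C(C)(C)O1
F4 | step 4 | (2E,6E,10R,11S)-10,11-epoxy-3,7,11-trimethyl-12-oxododeca-2,6-dien-1-yl acetate | O=C[C@@]1(C)O[C@@H]1CC/C(C)=C/CC/C(C)=C/COC(C)=O
F5 | step 4 | (2E,6E,10S,11R)-10-chloro-11-hydroxy-3,7,11-trimethyl-12-oxododeca-2,6-dien-1-yl acetate | O=C[C@@](C)(O)[C@@H](Cl)CC/C(C)=C/CC/C(C)=C/COC(C)=O
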